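**Retrosynthetic overview**

1. Cyclopentane locants: C-1 is the quaternary aryl carbon, C-2 the CH(CH3), C-3 the C(=CHBr), and C-4 and C-5 the two CH2 groups. The last steps are aryl bromination para to OH and, before it, addition of the C-1 methyl to an o-quinone methide, trans to the C-2 methyl.
2. Key disconnection: C-4 and C-5 are ethylene. One copper-mediated bromine-atom-transfer radical chain inserts ethylene between the benzylic carbon (future C-1, carrying aryl, phenylsulfonyl and Br) and the inner alkyne carbon (future C-3) of an acyclic alpha-bromo sulfone; the bromine atom ends on the alkyne terminus as the (E)-bromomethylene group.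
3. Enabling feature: C-1 is benzylic to the benzene ring and stands 1,3 to C-3, so a radical at C-1 is homopropargylic, and 5-exo-dig closure after one ethylene gives exactly the cyclopentane with its exocyclic alkene. The phenol oxygen ortho to C-1 then lets the temporary sulfone on C-1 leave as an o-quinone methide.
4. The acyclic precursor comes from 2-hydroxy-4-methylbenzaldehyde and (R)-but-3-yn-2-ol (source of the C-2 stereocentre) by palladium/zinc propargylation, sulfinate-for-hydroxyl exchange and bromination.
5. Ring order: the benzene ring is bought; the cyclopentane is the only ring made (key step).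

Key step: step 6

Assumption: the palladium/zinc propargylation is taken to proceed with net inversion at the propargylic carbon (anti SN2′ palladation, syn SE2′ addition), as is usual for allenylzinc reagents made this way.

Step 1
Reactants: 1 2-hydroxy-4-methylbenzaldehyde
Product: 2 4-methyl-2-[(triisopropylsilyl)oxy]benzaldehyde
Conditions: iPr3SiCl, imidazole, DMF, rt
Reagents that add atoms: chlorotriisopropylsilane, CC(C)[Si](Cl)(C(C)C)C(C)C
Why: Imidazole-promoted silylation of the phenol, chosen because the bulky silyl ether withstands the base of step 5 and keeps the later benzylic sulfone from eliminating to an o-quinone methide too early.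

Step 2
Reactants: 3 (R)-but-3-yn-2-ol
Product: 4 (R)-but-3-yn-2-yl methanesulfonate
Conditions: MsCl, Et3N, CH2Cl2, −78 °C
Reagents that add atoms: methanesulfonyl chloride, CS(=O)(=O)Cl
Why: Sulfonylation of the secondary alcohol at oxygen, so the stereocentre is kept and becomes the propargylic leaving group.

Step 3
Reactants: 2 4-methyl-2-[(triisopropylsilyl)oxy]benzaldehyde, 4 (R)-but-3-yn-2-yl methanesulfonate
Product: 6 (1S,2S)-2-methyl-1-{4-methyl-2-[(triisopropylsilyl)oxy]phenyl}but-3-yn-1-ol, via allenylzinc reagent 5 (not isolated)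
Conditions: Pd(OAc)2 (5 mol %), PPh3 (5 mol %), Et2Zn, THF, −78 to −20 °C; aq NH4Cl
Reagents that add atoms: none
Why: Marshall propargylation: zerovalent palladium displaces the mesylate anti (SN2′), transmetalation gives the allenylzinc 5, and its cyclic SE2′ addition to the aldehyde should set the methyl-bearing centre from 4 with net inversion and give mainly the anti carbinol, whose own configuration is lost later.

Step 4
Reactants: 6 (1S,2S)-2-methyl-1-{4-methyl-2-[(triisopropylsilyl)oxy]phenyl}but-3-yn-1-ol
Product: 7 triisopropyl{5-methyl-2-[(2S)-2-methyl-1-(phenylsulfonyl)but-3-yn-1-yl]phenoxy}silane (both epimers at the sulfonyl carbon)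
Conditions: PhSO2H, (CF3)2CHOH–CH2Cl2, rt
Reagents that add atoms: benzenesulfinic acid, OS(=O)c1ccccc1
Why: Dehydrative SN1 sulfonylation in an ionising solvent through the benzylic cation stabilised by the ortho oxygen and para methyl group, sulfinate bonding through sulfur; both epimers at the new sulfonyl carbon are equally useful and the neighbouring centre is not involved.

Step 5
Reactants: 7 triisopropyl{5-methyl-2-[(2S)-2-methyl-1-(phenylsulfonyl)but-3-yn-1-yl]phenoxy}silane
Product: 8 {2-[(2S)-1-bromo-2-methyl-1-(phenylsulfonyl)but-3-yn-1-yl]-5-methylphenoxy}triisopropylsilane (both epimers at the bromo carbon)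
Conditions: LiN(SiMe3)2, THF, −78 °C; then NBS, −78 °C
Reagents that add atoms: N-bromosuccinimide, O=C1CCC(=O)N1Br
Why: The C–H flanked by sulfone and aryl is more acidic than the alkyne C–H, and the lithiated sulfone is brominated by NBS (electrophilic halogenation of a sulfonyl carbanion), the new centre again needing no control.

Step 6
Reactants: 8 {2-[(2S)-1-bromo-2-methyl-1-(phenylsulfonyl)but-3-yn-1-yl]-5-methylphenoxy}triisopropylsilane, 9 ethylene
Product: 13 {2-[(2S,3E)-3-(bromomethylene)-2-methyl-1-(phenylsulfonyl)cyclopentyl]-5-methylphenoxy}triisopropylsilane (both C-1 epimers), via sulfonyl benzylic radical 10 (not isolated), via primary alkyl radical 11 (not isolated), via vinyl radical 12 (not isolated)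
Conditions: ethylene (40 bar), CuBr (5 mol %), tris(2-pyridylmethyl)amine (5 mol %), AIBN (10 mol %), benzene, 70 °C
Reagents that add atoms: none
Why: Proposed new method: monovalent copper (CuBr/tris(2-pyridylmethyl)amine) abstracts the bromine of 8 reversibly to give the tertiary benzylic sulfonyl radical 10, which adds to ethylene to give the primary radical 11, 11 cyclises onto the alkyne to the vinyl radical 12, and 12 takes bromine back from divalent copper bromide or from 8, so that both ring C–C bonds and the vinylic C–Br bond are made in one chain without any by-product. The closest known reaction types are the halogen-atom-transfer radical [3+2] annulation of homopropargylic alpha-halo malonates with 1-alkenes and the copper-catalysed Kharasch addition of alpha-bromo sulfones to alkenes; new are the tertiary benzylic sulfonyl radical and ethylene as the partner. The cyclopentane is closed in the 5-exo-dig mode, favoured over 6-endo-dig and accelerated by the fully substituted carbon in the tether. The sulfonyl-bearing ring carbon is formed as both epimers, which is harmless because it is made planar again in step 8, and the methyl-bearing stereocentre is not touched by any radical. The step needs E geometry at the new alkene and capture of ethylene before the chain breaks: the bent vinyl radical 12 should accept bromine on the lobe next to the ring CH2 and away from the CH(CH3) group (E is also the more stable isomer), the sulfone makes 10 electrophilic enough for an unactivated alkene, and reversible deactivation by copper lets the stabilised radical 10 wait for ethylene without dimerising.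

Step 7
Reactants: 13 {2-[(2S,3E)-3-(bromomethylene)-2-methyl-1-(phenylsulfonyl)cyclopentyl]-5-methylphenoxy}triisopropylsilane
Product: 14 2-[(2S,3E)-3-(bromomethylene)-2-methyl-1-(phenylsulfonyl)cyclopentyl]-5-methylphenol (both C-1 epimers)
Conditions: Bu4NF, AcOH, THF, 0 °C
Reagents that add atoms: none
Why: Fluoride cleaves the aryl silyl ether and the acetic acid buffer should deliver the o-hydroxybenzyl sulfone as the neutral phenol, which does not eliminate until base is added.

Step 8
Reactants: 14 2-[(2S,3E)-3-(bromomethylene)-2-methyl-1-(phenylsulfonyl)cyclopentyl]-5-methylphenol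
Product: 16 2-[(1R,2R,3E)-3-(bromomethylene)-1,2-dimethylcyclopentyl]-5-methylphenol, via o-quinone methide 15 (not isolated)
Conditions: MeMgBr (4 equiv), toluene–Et2O, −78 to 0 °C; aq NH4Cl
Reagents that add atoms: methylmagnesium bromide, C[Mg]Br
Why: The first equivalent of Grignard reagent deprotonates the phenol, the magnesium phenoxide expels sulfinate to the o-quinone methide 15, and conjugate (1,4) addition of a second equivalent should occur on the ring face opposite the neighbouring secondary methyl group, setting the quaternary centre with the two methyl groups trans and the aryl cis to the C-2 methyl.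

Step 9
Reactants: 16 2-[(1R,2R,3E)-3-(bromomethylene)-1,2-dimethylcyclopentyl]-5-methylphenol
Product: 17 4-bromo-2-[(1R,2R,3E)-3-(bromomethylene)-1,2-dimethylcyclopentyl]-5-methylphenol
Conditions: NBS (1 equiv), MeCN, −20 to 0 °C
Reagents that add atoms: N-bromosuccinimide, O=C1CCC(=O)N1Br
Why: Electrophilic aromatic bromination directed para to the hydroxyl group (the free ortho position lies between OH and CH3 and is hindered), while the electron-poor bromoalkene should not react.

**Compound list**

1 | 2-hydroxy-4-methylbenzaldehyde | Cc1ccc(C=O)c(O)c1 | starting material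
2 | 4-methyl-2-[(triisopropylsilyl)oxy]benzaldehyde | Cc1ccc(C=O)c(O[Si](C(C)C)(C(C)C)C(C)C)c1 | intermediate
3 | (R)-but-3-yn-2-ol | C[C@@H](O)C#C | starting material
4 | (R)-but-3-yn-2-yl methanesulfonate | C[C@@H](OS(C)(=O)=O)C#C | intermediate
5 | (aS)-buta-1,2-dien-1-yl(ethyl)zinc | CC=[C@@]=C[Zn]CC | intermediate (not isolated)
6 | (1S,2S)-2-methyl-1-{4-methyl-2-[(triisopropylsilyl)oxy]phenyl}but-3-yn-1-ol | Cc1ccc([C@@H](O)[C@@H](C)C#C)c(O[Si](C(C)C)(C(C)C)C(C)C)c1 | intermediate
7 | triisopropyl{5-methyl-2-[(2S)-2-methyl-1-(phenylsulfonyl)but-3-yn-1-yl]phenoxy}silane, both epimers at the sulfonyl carbon | Cc1ccc(C([C@@H](C)C#C)S(=O)(=O)c2ccccc2)c(O[Si](C(C)C)(C(C)C)C(C)C)c1 | intermediate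
8 | {2-[(2S)-1-bromo-2-methyl-1-(phenylsulfonyl)but-3-yn-1-yl]-5-methylphenoxy}triisopropylsilane, both epimers at the bromo carbon | Cc1ccc(C(Br)([C@@H](C)C#C)S(=O)(=O)c2ccccc2)c(O[Si](C(C)C)(C(C)C)C(C)C)c1 | intermediate
9 | ethylene | C=C | starting material
10 | tertiary benzylic sulfonyl radical formed from 8 by loss of bromine | Cc1ccc([C]([C@@H](C)C#C)S(=O)(=O)c2ccccc2)c(O[Si](C(C)C)(C(C)C)C(C)C)c1 | intermediate (not isolated)
11 | (4S)-4-methyl-3-{4-methyl-2-[(triisopropylsilyl)oxy]phenyl}-3-(phenylsulfonyl)hex-5-yn-1-yl radical | [CH2]CC([C@@H](C)C#C)(c1ccc(C)cc1O[Si](C(C)C)(C(C)C)C(C)C)S(=O)(=O)c1ccccc1 | intermediate (not isolated)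
12 | exocyclic vinyl radical: [(2S)-2-methyl-3-{4-methyl-2-[(triisopropylsilyl)oxy]phenyl}-3-(phenylsulfonyl)cyclopentylidene]methyl radical | Cc1ccc(C2(S(=O)(=O)c3ccccc3)CCC(=[CH])[C@@H]2C)c(O[Si](C(C)C)(C(C)C)C(C)C)c1 | intermediate (not isolated)
13 | {2-[(2S,3E)-3-(bromomethylene)-2-methyl-1-(phenylsulfonyl)cyclopentyl]-5-methylphenoxy}triisopropylsilane, both C-1 epimers | Cc1ccc(C2(S(=O)(=O)c3ccccc3)CC/C(=C\Br)[C@@H]2C)c(O[Si](C(C)C)(C(C)C)C(C)C)c1 | intermediate
14 | 2-[(2S,3E)-3-(bromomethylene)-2-methyl-1-(phenylsulfonyl)cyclopentyl]-5-methylphenol, both C-1 epimers | Cc1ccc(C2(S(=O)(=O)c3ccccc3)CC/C(=C\Br)[C@@H]2C)c(O)c1 | intermediate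
15 | 6-[(2R,3E)-3-(bromomethylene)-2-methylcyclopentylidene]-3-methylcyclohexa-2,4-dien-1-one (o-quinone methide) | CC1=CC(=O)C(=C2CC/C(=C\Br)[C@@H]2C)C=C1 | intermediate (not isolated)
16 | 2-[(1R,2R,3E)-3-(bromomethylene)-1,2-dimethylcyclopentyl]-5-methylphenol | Cc1ccc([C@]2(C)CC/C(=C\Br)[C@@H]2C)c(O)c1 | intermediate
17 | 4-bromo-2-[(1R,2R,3E)-3-(bromomethylene)-1,2-dimethylcyclopentyl]-5-methylphenol | Cc1cc(O)c([C@]2(C)CC/C(=C\Br)[C@@H]2C)cc1Br | target

**Step count and risks**

Total step count: 9. Longest linear sequence: 8 steps (from 1 through steps 1, 3, 4, 5, 6, 7, 8 and 9; the same length from 3).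

Steps most likely to fail:

1. Step 6 (proposed new method). The stabilised tertiary radical may capture ethylene too slowly, so that reduction back to the sulfone, loss of HBr to a vinyl sulfone, or bromine return at the open-chain stage takes over; bromine transfer to the vinyl radical may also erode the E geometry. The fallback uses only known reactions, sets out from 7 and comes back at 16. Compound 7 would be deprotonated with LiN(SiMe3)2 and the sulfonyl carbanion alkylated with ethylene oxide and BF3·OEt2 to give (4S)-4-methyl-3-{4-methyl-2-[(triisopropylsilyl)oxy]phenyl}-3-(phenylsulfonyl)hex-5-yn-1-ol F1. Appel-type iodination (I2, PPh3, imidazole) should give {2-[(4S)-1-iodo-4-methyl-3-(phenylsulfonyl)hex-5-yn-3-yl]-5-methylphenoxy}triisopropylsilane F2. Iodine-atom-transfer 5-exo-dig radical cyclisation ((Bu3Sn)2, light, benzene, 80 °C) should then give {2-[(2S,3E)-3-(iodomethylene)-2-methyl-1-(phenylsulfonyl)cyclopentyl]-5-methylphenoxy}triisopropylsilane F3, the Z isomer being removed. Desilylation as in step 7 would give 2-[(2S,3E)-3-(iodomethylene)-2-methyl-1-(phenylsulfonyl)cyclopentyl]-5-methylphenol F4, and conjugate methylation as in step 8 would give 2-[(1R,2R,3E)-3-(iodomethylene)-1,2-dimethylcyclopentyl]-5-methylphenol F5. Iodine–lithium exchange (t-BuLi, Et2O, −78 °C) and quenching with BrCl2CCCl2Br should deliver 16 with retention of the alkene geometry.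

2. Step 8. The o-quinone methide may tautomerise to a 2-cyclopentenylphenol by proton loss under the basic conditions, or the methyl group may add with too little preference for the face opposite the C-2 methyl. The fallback sets out from 13 and comes back at 16; it replaces the basic conjugate addition by a cationic substitution on the protected compound. Treating 13 with AlMe3 in CH2Cl2 (−78 to 0 °C) should ionise the tertiary benzylic sulfone and transfer methyl from aluminium (alkylative desulfonylation) to give {2-[(1R,2R,3E)-3-(bromomethylene)-1,2-dimethylcyclopentyl]-5-methylphenoxy}triisopropylsilane F6, and Bu4NF would then give 16.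

3. Step 4. The benzylic cation may lose a proton to give a conjugated enyne, or the acid may cleave the silyl ether, instead of the cation being captured by sulfinate. The fallback sets out from 6 and comes back at 7; it avoids the cation. A phosphine/disulfide thioetherification of the Mitsunobu type (PBu3, PhSSPh, THF) should give triisopropyl{5-methyl-2-[(2S)-2-methyl-1-(phenylsulfanyl)but-3-yn-1-yl]phenoxy}silane F7 by SN2 displacement, and oxidation with mCPBA (2.2 equiv, CH2Cl2, 0 °C) would give 7.

Further compounds

F1 | step 6 | (4S)-4-methyl-3-{4-methyl-2-[(triisopropylsilyl)oxy]phenyl}-3-(phenylsulfonyl)hex-5-yn-1-ol | OCCC([C@@H](C)C#C)(c1ccc(C)cc1O[Si](C(C)C)(C(C)C)C(C)C)S(=O)(=O)c1ccccc1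
F2 | step 6 | {2-[(4S)-1-iodo-4-methyl-3-(phenylsulfonyl)hex-5-yn-3-yl]-5-methylphenoxy}triisopropylsilane | ICCC([C@@H](C)C#C)(c1ccc(C)cc1O[Si](C(C)C)(C(C)C)C(C)C)S(=O)(=O)c1ccccc1
F3 | step 6 | {2-[(2S,3E)-3-(iodomethylene)-2-methyl-1-(phenylsulfonyl)cyclopentyl]-5-methylphenoxy}triisopropylsilane | Cc1ccc(C2(S(=O)(=O)c3ccccc3)CC/C(=C\I)[C@@H]2C)c(O[Si](C(C)C)(C(C)C)C(C)C)c1
F4 | step 6 | 2-[(2S,3E)-3-(iodomethylene)-2-methyl-1-(phenylsulfonyl)cyclopentyl]-5-methylphenol | Cc1ccc(C2(S(=O)(=O)c3ccccc3)CC/C(=C\I)[C@@H]2C)c(O)c1
F5 | step 6 | 2-[(1R,2R,3E)-3-(iodomethylene)-1,2-dimethylcyclopentyl]-5-methylphenol | Cc1ccc([C@]2(C)CC/C(=C\I)[C@@H]2C)c(O)c1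
F6 | step 8 | {2-[(1R,2R,3E)-3-(bromomethylene)-1,2-dimethylcyclopentyl]-5-methylphenoxy}triisopropylsilane | Cc1ccc([C@]2(C)CC/C(=C\Br)[C@@H]2C)c(O[Si](C(C)C)(C(C)C)C(C)C)c1
F7 | step 4 | triisopropyl{5-methyl-2-[(2S)-2-methyl-1-(phenylsulfanyl)but-3-yn-1-yl]phenoxy}silane | Cc1ccc(C(Sc2ccccc2)[C@@H](C)C#C)c(O[Si](C(C)C)(C(C)C)C(C)C)c1
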